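**Strategy.** Each pyranone ring C of this C3–C3''-linked biflavanone is a β-aryloxy ketone, so both O1–C2 bonds are retro-oxa-Michael bonds and the 1,4-diketone C4–C3–C3''–C4'' maps onto a 2,3-diaroylbuta-1,3-diene. An achiral, unsymmetrical (2E,3E)-bis-chalcone is therefore built from a fulgide (bis-arylidenesuccinic anhydride, made by two Stobbe condensations) through two successive aryllithium acylations. A cinchona aminothiourea then closes it in a double 6-endo oxa-Michael/kinetic-protonation cascade that forms both heterocycles, including the O1–C2 bond of the 5,7-dioxygenated unit, and all four stereocentres (cis,cis; 2R,3R,2''R,3''R) in one operation. Neutral hydrogenolysis of two benzyl ethers ends the route.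

Key step: step 9

Numbering used below: unit 1 is the 5,7-dioxygenated flavanone (O1, C2, C3, C4); unit 2 is the 5-hydroxy-7-methoxy flavanone (O1'', C2'', C3'', C4'').

Assumption: the aminothiourea pseudoenantiomer is taken to be the one that directs each phenoxide to the enone face that gives the 2R centres.

Step 1
Reactants: 1 diethyl succinate; 2 4-methoxybenzaldehyde
Product: 4 diethyl (E)-2-(4-methoxybenzylidene)succinate, via Stobbe half-ester 3 (not isolated)
Conditions: NaOEt, EtOH, reflux; then conc. H2SO4 (excess over NaOEt), EtOH, reflux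
Reagents that add atoms: ethanol, CCO
Why: Stobbe condensation (aldol addition of the succinate enolate, lactonisation to a paraconate, E1cB ring opening that places the aryl group anti to the ester on the new alkene) gives the (E)-half-ester, and Fischer esterification in the same ethanolic solution after acidification restores the diester, which unlike the carboxylate can enolise for a second condensation.

Step 2
Reactants: 4 diethyl (E)-2-(4-methoxybenzylidene)succinate; 2 4-methoxybenzaldehyde
Product: 6 (2E,3E)-2,3-bis(4-methoxybenzylidene)succinic acid, via half-ester sodium salt 5 (not isolated)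
Conditions: NaOEt, EtOH, reflux; then aq NaOH, reflux; then HCl; crystallisation
Reagents that add atoms: sodium hydroxide, [Na+].[OH-]
Why: Second Stobbe condensation at the remaining CH2 group of 4 (extended ester enolate, aldol addition, paraconate lactone, E1cB opening with the new aryl group again anti to the carbonyl on its alkene carbon), followed by saponification of the remaining ethyl ester in the same pot, with the (2E,3E)-diacid expected to be purified by crystallisation.

Step 3
Reactants: 6 (2E,3E)-2,3-bis(4-methoxybenzylidene)succinic acid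
Product: 7 (3E,4E)-3,4-bis(4-methoxybenzylidene)oxolane-2,5-dione
Conditions: AcCl, reflux, exclusion of light
Reagents that add atoms: none
Why: Cyclodehydration of the 1,4-diacid to the five-membered anhydride (fulgide formation), with the E,E-diene expected to be kept when light is excluded, since fulgides photoisomerise and photocyclise.

Step 4
Reactants: 8 3,5-bis(benzyloxy)phenol
Product: 9 1,3-bis(benzyloxy)-5-(methoxymethoxy)benzene
Conditions: NaH, MOMCl, DMF, 0 °C to rt
Reagents that add atoms: chloromethyl methyl ether, COCCl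
Why: O-Alkylation of the sodium phenoxide (Williamson-type acetal formation) installs the MOM group that later directs the metalation and is the only group to be removed before ring closure.

Step 5
Reactants: 9 1,3-bis(benzyloxy)-5-(methoxymethoxy)benzene; 7 (3E,4E)-3,4-bis(4-methoxybenzylidene)oxolane-2,5-dione
Product: 12 methyl (2E,3E)-4-[2,4-bis(benzyloxy)-6-(methoxymethoxy)phenyl]-2,3-bis(4-methoxybenzylidene)-4-oxobutanoate, via aryllithium 10 (not isolated), via lithium carboxylate 11 (not isolated)
Conditions: n-BuLi, TMEDA, THF, −20 to 0 °C; cannulate into 7, THF, −78 °C; then MeI, DMPU, −78 °C to rt, dark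
Reagents that add atoms: iodomethane, CI
Why: Directed ortho-metalation next to the chelating OMOM group gives 10, whose acyl substitution on the C2-symmetric anhydride can give only one keto-carboxylate (the doubly ortho-flanked aryl ketone should resist a second addition), and O-alkylation of the carboxylate by MeI gives the ester.

Step 6
Reactants: 13 5-methoxybenzene-1,3-diol
Product: 14 1-methoxy-3,5-bis(methoxymethoxy)benzene
Conditions: NaH (2.2 equiv), MOMCl (2.2 equiv), DMF, 0 °C to rt
Reagents that add atoms: chloromethyl methyl ether, COCCl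
Why: Double O-alkylation of the bis-phenoxide (Williamson-type acetal formation) gives the bis-MOM ether whose position between the two acetals is the one to be metalated.

Step 7
Reactants: 14 1-methoxy-3,5-bis(methoxymethoxy)benzene; 12 methyl (2E,3E)-4-[2,4-bis(benzyloxy)-6-(methoxymethoxy)phenyl]-2,3-bis(4-methoxybenzylidene)-4-oxobutanoate
Product: 16 (2E,3E)-1-[2,4-bis(benzyloxy)-6-(methoxymethoxy)phenyl]-4-[4-methoxy-2,6-bis(methoxymethoxy)phenyl]-2,3-bis(4-methoxybenzylidene)butane-1,4-dione, via aryllithium 15 (not isolated)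
Conditions: n-BuLi, THF, 0 °C; cannulate into 12, THF, −78 to −40 °C; NH4Cl aq, dark
Reagents that add atoms: none
Why: Directed ortho-metalation between the two OMOM groups (para to OMe) followed by acyl substitution at the methyl ester; the ketone already present and the new one have no α-hydrogen and are shielded by two ortho-alkoxy groups, so 1,2-addition to them is expected to be slow.

Step 8
Reactants: 16 (2E,3E)-1-[2,4-bis(benzyloxy)-6-(methoxymethoxy)phenyl]-4-[4-methoxy-2,6-bis(methoxymethoxy)phenyl]-2,3-bis(4-methoxybenzylidene)butane-1,4-dione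
Product: 17 (2E,3E)-1-[2,4-bis(benzyloxy)-6-hydroxyphenyl]-4-(2,6-dihydroxy-4-methoxyphenyl)-2,3-bis(4-methoxybenzylidene)butane-1,4-dione
Conditions: HCl (cat.) in MeOH, THF, rt, dark; stop at full conversion, NaHCO3 aq
Reagents that add atoms: none
Why: Acid-catalysed transacetalisation to methanol cleaves the three aryl MOM ethers, which the ortho carbonyl activates, while benzyl and methyl ethers stay; room temperature and a prompt neutral work-up are chosen to avoid acid-promoted ring closure.

Step 9
Reactants: 17 (2E,3E)-1-[2,4-bis(benzyloxy)-6-hydroxyphenyl]-4-(2,6-dihydroxy-4-methoxyphenyl)-2,3-bis(4-methoxybenzylidene)butane-1,4-dione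
Product: 19 (2R,3R)-5,7-bis(benzyloxy)-3-[(2R,3R)-5-hydroxy-7-methoxy-2-(4-methoxyphenyl)-4-oxochroman-3-yl]-2-(4-methoxyphenyl)chroman-4-one, via monocyclised chalcone 18 (not isolated)
Conditions: 9-epi-aminoquinine- or 9-epi-aminoquinidine-derived N-[3,5-bis(trifluoromethyl)phenyl]thiourea (20 mol %, pseudoenantiomer chosen for the 2R,2''R configuration), toluene/CH2Cl2, −20 °C, dark; AcOH quench, chromatography
Reagents that add atoms: none
Why: The quinuclidine nitrogen of the catalyst deprotonates a carbonyl-chelated 2-hydroxyl while the thiourea hydrogen-bonds the enone carbonyl, and the phenoxide adds to the β-carbon (expected first at C2'' of the more reactive 2,6-dihydroxyaryl unit 2, then at C2 of unit 1) in two successive intramolecular oxa-Michael additions, each followed by C-protonation of the enolate. The closest known reaction is the aminothiourea-catalysed enantioselective cyclisation of 2'-hydroxychalcones, α-alkoxycarbonyl-substituted ones included, to flavanones. Each ring C closes in the 6-endo-trig mode, and the closure of unit 1 forms its O1–C2 bond. C2 and C2'' are set by the catalyst, which should shield the same enantioface of two nearly identical enones and so give the homochiral 2R,2''R pair; C3 and C3'' are set by kinetic protonation of each enolate anti to the 2-aryl group, which A(1,2) strain with the C3 substituent forces pseudoaxial, and this gives the 2,3-cis relationship in both rings. The step needs enantioface selectivity in both additions and α-protonation without later epimerisation or retro-addition; low temperature, a non-polar medium, the 5''-OH to C4''=O hydrogen bond and the acidic quench are meant to secure this, and the diastereomer with unlike C2/C2'' configuration, into which most minor enantiofacial events are channelled, is removed by chromatography.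

Step 10
Reactants: 19 (2R,3R)-5,7-bis(benzyloxy)-3-[(2R,3R)-5-hydroxy-7-methoxy-2-(4-methoxyphenyl)-4-oxochroman-3-yl]-2-(4-methoxyphenyl)chroman-4-one
Product: 20 (2R,3R)-5,7-dihydroxy-3-[(2R,3R)-5-hydroxy-7-methoxy-2-(4-methoxyphenyl)-4-oxochroman-3-yl]-2-(4-methoxyphenyl)chroman-4-one
Conditions: H2 (1 atm), Pd/C (10 %), EtOAc, rt, monitored closely
Reagents that add atoms: none
Why: Hydrogenolysis of the two aryl benzyl ethers under neutral conditions, so that no acid or base reaches the epimerisable C3/C3'' centres or the retro-Michael-labile C2/C2'' centres.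

**Compound list**

1 | diethyl succinate | CCOC(=O)CCC(=O)OCC | starting material
2 | 4-methoxybenzaldehyde | COc1ccc(C=O)cc1 | starting material
3 | (E)-3-(ethoxycarbonyl)-4-(4-methoxyphenyl)but-3-enoic acid | CCOC(=O)/C(=C/c1ccc(OC)cc1)CC(=O)O | intermediate
4 | diethyl (E)-2-(4-methoxybenzylidene)succinate | CCOC(=O)/C(=C/c1ccc(OC)cc1)CC(=O)OCC | intermediate
5 | sodium (2E,3E)-4-ethoxy-2,3-bis(4-methoxybenzylidene)-4-oxobutanoate | CCOC(=O)/C(=C/c1ccc(OC)cc1)C(=C/c1ccc(OC)cc1)\C(=O)[O-].[Na+] | intermediate
6 | (2E,3E)-2,3-bis(4-methoxybenzylidene)succinic acid | OC(=O)/C(=C/c1ccc(OC)cc1)C(=C/c1ccc(OC)cc1)\C(=O)O | intermediate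
7 | (3E,4E)-3,4-bis(4-methoxybenzylidene)oxolane-2,5-dione | COc1ccc(/C=C2/C(=O)OC(=O)/C2=C/c2ccc(OC)cc2)cc1 | intermediate
8 | 3,5-bis(benzyloxy)phenol | Oc1cc(OCc2ccccc2)cc(OCc2ccccc2)c1 | starting material
9 | 1,3-bis(benzyloxy)-5-(methoxymethoxy)benzene | COCOc1cc(OCc2ccccc2)cc(OCc2ccccc2)c1 | intermediate
10 | [2,4-bis(benzyloxy)-6-(methoxymethoxy)phenyl]lithium | [Li]c1c(OCOC)cc(OCc2ccccc2)cc1OCc1ccccc1 | intermediate
11 | lithium (2E,3E)-4-[2,4-bis(benzyloxy)-6-(methoxymethoxy)phenyl]-2,3-bis(4-methoxybenzylidene)-4-oxobutanoate | [Li+].[O-]C(=O)/C(=C/c1ccc(OC)cc1)C(=C/c1ccc(OC)cc1)\C(=O)c1c(OCOC)cc(OCc2ccccc2)cc1OCc1ccccc1 | intermediate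
12 | methyl (2E,3E)-4-[2,4-bis(benzyloxy)-6-(methoxymethoxy)phenyl]-2,3-bis(4-methoxybenzylidene)-4-oxobutanoate | COC(=O)/C(=C/c1ccc(OC)cc1)C(=C/c1ccc(OC)cc1)\C(=O)c1c(OCOC)cc(OCc2ccccc2)cc1OCc1ccccc1 | intermediate
13 | 5-methoxybenzene-1,3-diol | COc1cc(O)cc(O)c1 | starting material
14 | 1-methoxy-3,5-bis(methoxymethoxy)benzene | COCOc1cc(OC)cc(OCOC)c1 | intermediate
15 | [4-methoxy-2,6-bis(methoxymethoxy)phenyl]lithium | [Li]c1c(OCOC)cc(OC)cc1OCOC | intermediate
16 | (2E,3E)-1-[2,4-bis(benzyloxy)-6-(methoxymethoxy)phenyl]-4-[4-methoxy-2,6-bis(methoxymethoxy)phenyl]-2,3-bis(4-methoxybenzylidene)butane-1,4-dione | COCOc1cc(OC)cc(OCOC)c1C(=O)/C(=C/c1ccc(OC)cc1)C(=C/c1ccc(OC)cc1)\C(=O)c1c(OCOC)cc(OCc2ccccc2)cc1OCc1ccccc1 | intermediate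
17 | (2E,3E)-1-[2,4-bis(benzyloxy)-6-hydroxyphenyl]-4-(2,6-dihydroxy-4-methoxyphenyl)-2,3-bis(4-methoxybenzylidene)butane-1,4-dione | COc1cc(O)c(c(O)c1)C(=O)/C(=C/c1ccc(OC)cc1)C(=C/c1ccc(OC)cc1)\C(=O)c1c(O)cc(OCc2ccccc2)cc1OCc1ccccc1 | intermediate
18 | (E)-1-[2,4-bis(benzyloxy)-6-hydroxyphenyl]-2-[(2R,3R)-5-hydroxy-7-methoxy-2-(4-methoxyphenyl)-4-oxochroman-3-yl]-3-(4-methoxyphenyl)prop-2-en-1-one | COc1ccc(/C=C(/C(=O)c2c(O)cc(OCc3ccccc3)cc2OCc2ccccc2)[C@H]2C(=O)c3c(O)cc(OC)cc3O[C@H]2c2ccc(OC)cc2)cc1 | intermediate
19 | (2R,3R)-5,7-bis(benzyloxy)-3-[(2R,3R)-5-hydroxy-7-methoxy-2-(4-methoxyphenyl)-4-oxochroman-3-yl]-2-(4-methoxyphenyl)chroman-4-one | COc1ccc([C@@H]2Oc3cc(OCc4ccccc4)cc(OCc4ccccc4)c3C(=O)[C@@H]2[C@H]2C(=O)c3c(O)cc(OC)cc3O[C@H]2c2ccc(OC)cc2)cc1 | intermediate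
20 | (2R,3R)-5,7-dihydroxy-3-[(2R,3R)-5-hydroxy-7-methoxy-2-(4-methoxyphenyl)-4-oxochroman-3-yl]-2-(4-methoxyphenyl)chroman-4-one | COc1ccc([C@@H]2Oc3cc(O)cc(O)c3C(=O)[C@@H]2[C@H]2C(=O)c3c(O)cc(OC)cc3O[C@H]2c2ccc(OC)cc2)cc1 | target

**Step count.** Total: 10 steps. Longest linear sequence: 8 steps (steps 1, 2, 3, 5, 7, 8, 9, 10).

**Steps most likely to fail**

Step 9. The catalyst may discriminate poorly between the enone faces of an α-branched, weakly activated chalcone. The amine may also epimerise C3/C3'' or allow γ-protonation of the intermediate dienolate to a conjugated ene-dione during a slow reaction. The fallback gives up catalyst control and sets out from 17. An achiral base (catalytic 1,4-diazabicyclo[2.2.2]octane, toluene, 0 °C, acidic quench) should close both rings under the same kinetic protonation control. After removal of the unlike diastereomer by chromatography on silica, this should leave the racemate of the cis,cis compound, that is 19 together with its enantiomer, the (2S,3S,2''S,3''S) dibenzyl biflavanone (2S,3S)-5,7-bis(benzyloxy)-3-[(2S,3S)-5-hydroxy-7-methoxy-2-(4-methoxyphenyl)-4-oxochroman-3-yl]-2-(4-methoxyphenyl)chroman-4-one F1. Preparative HPLC on an amylose tris(3,5-dimethylphenylcarbamate) phase then removes F1, and the route is rejoined at 19.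

Step 7. The aryllithium may add in conjugate fashion to the enone, or attack the first ketone, instead of substituting at the ester. The fallback sets out from 12 and replaces the organolithium by an acylative cross-coupling that ketones and enones tolerate. LiOH in THF/water, followed by dilute HCl, saponifies 12 to the keto acid (2E,3E)-4-[2,4-bis(benzyloxy)-6-(methoxymethoxy)phenyl]-2,3-bis(4-methoxybenzylidene)-4-oxobutanoic acid F2. 1-Chloro-N,N,2-trimethylprop-1-en-1-amine converts F2 under neutral, MOM-compatible conditions into the acid chloride (2E,3E)-4-[2,4-bis(benzyloxy)-6-(methoxymethoxy)phenyl]-2,3-bis(4-methoxybenzylidene)-4-oxobutanoyl chloride F3. Aryllithium 15 is transmetalated with ZnCl2 to [4-methoxy-2,6-bis(methoxymethoxy)phenyl]zinc chloride F4, and F3 and F4 are joined with Pd(PPh3)4 (zerovalent palladium, Negishi acylation) to come back at 16.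

Step 5. The aryllithium may add twice or at both carbonyls of the anhydride, and O-methylation of the lithium carboxylate in the same flask may be incomplete or may take place on the ring-closed lactol form. The fallback sets out from 7 and desymmetrises the anhydride first. N,O-Dimethylhydroxylamine opens 7 to the Weinreb amide acid (2E,3E)-4-[methoxy(methyl)amino]-2,3-bis(4-methoxybenzylidene)-4-oxobutanoic acid F5. After deprotonation of the acid with i-PrMgCl, aryllithium 10 adds to the amide and the chelated tetrahedral intermediate stops at the ketone. Work-up with dilute HCl gives the keto acid F2 described above, which trimethylsilyldiazomethane in MeOH/toluene esterifies to come back at 12.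

Further compounds
F1 | step 9 | (2S,3S)-5,7-bis(benzyloxy)-3-[(2S,3S)-5-hydroxy-7-methoxy-2-(4-methoxyphenyl)-4-oxochroman-3-yl]-2-(4-methoxyphenyl)chroman-4-one | COc1ccc([C@H]2Oc3cc(OCc4ccccc4)cc(OCc4ccccc4)c3C(=O)[C@H]2[C@@H]2C(=O)c3c(O)cc(OC)cc3O[C@@H]2c2ccc(OC)cc2)cc1
F2 | step 7 | (2E,3E)-4-[2,4-bis(benzyloxy)-6-(methoxymethoxy)phenyl]-2,3-bis(4-methoxybenzylidene)-4-oxobutanoic acid | OC(=O)/C(=C/c1ccc(OC)cc1)C(=C/c1ccc(OC)cc1)\C(=O)c1c(OCOC)cc(OCc2ccccc2)cc1OCc1ccccc1
F3 | step 7 | (2E,3E)-4-[2,4-bis(benzyloxy)-6-(methoxymethoxy)phenyl]-2,3-bis(4-methoxybenzylidene)-4-oxobutanoyl chloride | ClC(=O)/C(=C/c1ccc(OC)cc1)C(=C/c1ccc(OC)cc1)\C(=O)c1c(OCOC)cc(OCc2ccccc2)cc1OCc1ccccc1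
F4 | step 7 | [4-methoxy-2,6-bis(methoxymethoxy)phenyl]zinc chloride | Cl[Zn]c1c(OCOC)cc(OC)cc1OCOC
F5 | step 5 | (2E,3E)-4-[methoxy(methyl)amino]-2,3-bis(4-methoxybenzylidene)-4-oxobutanoic acid | CON(C)C(=O)/C(=C/c1ccc(OC)cc1)C(=C/c1ccc(OC)cc1)\C(=O)O
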